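## Structural features

The target is a symmetrical dimer: two identical 5,7-dihydroxy-2,2-dimethylchroman units are bonded through their C6 carbons to one methine carbon, which also carries a 5-methylhexyl chain (a 6-methylheptane-1,1-diyl bridge). Each aromatic ring (ring A and its twin) is fully substituted and bears an (R)-2-methylbutanoyl group on C8, between the 7-hydroxyl that chelates the ketone and the pyran oxygen O1 on C8a, so the oxygens on C5, C7 and C8a are mutually meta. The only stereocentres are the two acyl α-carbons, which are far apart and adjacent to no other stereocentre; the bridging methine carries two identical aryl groups and is not stereogenic as long as both halves keep the same configuration. Both centres are α to an aryl ketone and can epimerise by enolisation under strong acid or base at every stage after they are attached, not only during chain building, and one inverted centre would give meso-type diastereomers. Further fragile features are the electron-rich phloroglucinol rings (oxidation, competing C- and O-alkylation), the doubly benzylic methine flanked by four ortho oxygens (retro-Friedel–Crafts cleavage or xanthene formation in strong acid) and the chroman ether, which can open and reclose under forcing acid. The real difficulty is regiochemical and steric: the pyran ring must close onto the phenol ortho to the acyl group (acyl on C8, not C6), and two hexasubstituted rings must be joined at one carbon. The key step exploits the 1,3,5-oxygen pattern of ring A with the acyl group on C8: a linear 3,5,7-triketo ester whose chain C6 attacks the ester carbon (chain C1) gives exactly this pattern, forming the ring bond between C8 and a neighbouring oxygen-bearing carbon (C7 or, before desymmetrisation, the equivalent C8a) from an open chain that already carries the (R)-sec-butyl ketone.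

## Logic of the disconnections

21 to two molecules of 18 and one of 19. The two bonds from the bridging methine to C6 of each ring are cut. They are the only bonds holding the three building blocks together, the halves are identical, and the methine is at the oxidation level of an aldehyde carbon. The cut halves the problem and leaves an arene, 18, whose single unsubstituted ring carbon is the one required. The forward step must arylate one carbon twice (through 20) at a crowded centre, under conditions mild enough to spare both α-centres, the pyran ethers and the new diarylmethine.

18 to 16 (through 17). No skeletal bond is cut; the C3–C4 bond is taken back to an alkene and the 5-hydroxyl to its benzyl ether. This lets the pyran ring be made as a chromene by a condensation that needs no strong acid, and keeps the oxygen para to the acyl group masked until the ring exists. The forward step is one reduction that must saturate the alkene and cleave the ether without reducing the chelated aryl ketone.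

16 to 13 and 14. The C4–C4a and O1–C2 bonds of the pyran ring are cut, removing a five-carbon unit. In 13 the para oxygen is blocked, so the two free phenols and the two free ring carbons are equivalent by symmetry and closure is possible only onto a phenol ortho to the acyl group. The C8-versus-C6 problem is thus solved by the substrate. The forward step (through 15) must stop after one annulation.

13 to 12. The benzylic O–C bond on the para oxygen is cut. This returns the symmetric triol. The forward step must distinguish the para hydroxyl from the two ortho hydroxyls, which rests on its higher acidity and on the chelation and crowding of the other two.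

12 to 9 (key disconnection). The ring bond between the acyl-bearing carbon and a neighbouring oxygen-bearing carbon is cut (chain C6–chain C1), and the three phenols are read as two ketones and an ester. The arene becomes an unbranched chain of alternating carbonyl groups, and the acyl group with its stereocentre is in place before the ring exists, so no ring acylation with an epimerisable acyl donor is needed. The forward step (through 10 and 11) must fold in the Claisen sense and not the aldol sense, and must leave chain C8 untouched.

9 to 7 and 3. The chain C6–C7 bond, next to the ketone that carries the stereocentre, is cut. This gives a simple diketo ester and a chiral acyl donor. The forward step needs the terminal carbon of 8 to be acylated faster than 3 loses its α-proton, and needs an acyl donor that stops at the ketone level; the amide function of 3 meets the second demand.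

7 to 4 and 5, and 3 to 1. The C4–C5 bond of 7 is cut in the same way (terminal acylation of 6), and the amide C–N bond of 3 is cut back to 1 (through 2). Both cuts end at commercial materials: 1 supplies both stereocentres of 21, and 4 and 5 supply all six carbons of ring A. The only demand is that the activation of 1 avoids a ketene.

## Other disconnections considered

Alternative 1: The cut is at the bond between each carbonyl carbon and its α-carbon, with the ketones read as carbinols. The forward key step is a twofold catalytic asymmetric crotylboration of the tetra-O-benzyl dialdehyde A1 (an E-crotylboronate under a chiral phosphoric acid), giving the bis-homoallylic alcohol A2 with both methyl-bearing centres R.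
- In its favour: the stereocentres come from a catalyst and are set late on an achiral dimer, so no epimerisable centre has to survive polyanion, benzylation or bridging chemistry. Either enantiomer is accessible, and a twofold reaction on a symmetric substrate tends to enrich the major enantiomer of the doubly reacted product. On these points it is the better plan.
- Against it here: each formyl group is flanked by two ortho oxygens and is a poor partner for a closed six-membered allylboration transition state. Two carbinol centres are made only to be oxidised away. The vinyl groups must be saturated before that oxidation, because a β,γ-unsaturated α-methyl ketone would epimerise or move into conjugation, and the saturation must spare four benzyl ethers. A1 needs a separate multi-step route ending in a twofold formylation.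
- Comparison: structurally the step forms two C–C bonds but no ring and leaves the arene, pyran and bridge problems open, whereas step 4 builds ring A with its acyl group in place. Mechanistically it depends on double catalyst control at hindered sites, against a substrate-controlled folding. In step economy it is clearly longer than the eight steps chosen.

Alternative 2: The cut is at C4–C4a and O1–C2 of both pyran rings at once, with the bridge already in place. In the forward direction the bis(1,1-dimethylpropargyl) ether A3 is heated; each aryl propargyl ether undergoes Claisen rearrangement to the free ortho carbon, hydrogen shift and oxa-6π closure, giving the bis-chromene A4.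
- In its favour: the pericyclic cascade is regiospecific, needs neither acid nor base, and closes both rings in one operation. In regiocontrol it is the equal of the chosen plan (both rest on the para benzyl ether), and its endgame is the same hydrogenation as step 7.
- Against it here: the bridge must be made before the rings, from 13, which has two equivalent nucleophilic ring carbons and would tend to give oligomers with 19, whereas 18 has a single reactive site. To reach A3, one of two chelated, crowded hydroxyls on each ring must be etherified with a tertiary propargylic electrophile. The cascade needs prolonged heating of a compound with two enolisable stereocentres and a hindered diarylmethine.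
- Comparison: structurally it forms the same two ring bonds per half as step 6. Mechanistically it is a sigmatropic route where step 6 is a condensation. In step economy it needs five operations after 12 (benzylation, bridging, etherification, cascade, hydrogenation) against four.

Alternative 3: The cut is at the aryl–acyl bond C8–C(=O) and at C8a–O1. In the forward direction a fluoride source releases the aryne A6 from the silyl triflate A5; the carboxylate of 1 adds at the aryne carbon remote from the neighbouring benzyloxy group, and the aryl anion so formed takes over the acyl group, giving the ortho-hydroxyaryl ketone A7.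
- In its favour: A7 arrives with the chelated hydroxyl (the future O1) already distinguished from the two benzylated oxygens, which is better than the mono-benzylation of step 5. No cryogenic polyanion chemistry is needed, and the aryl–acyl bond is made in one step from 1; in operations from the chiral acid to the arene it is the better plan.
- Against it here: A5 is not commercial and costs several steps, so the total is no shorter. The acyl shift passes through a strained four-membered arrangement and competes with simple protonation after O-arylation, more so for an α-branched acid. The hot, basic fluoride medium and the aryl anion threaten the α-stereocentre. The later pyran annulation would have to use a single chelated phenol.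
- Comparison: structurally the ring is bought ready-made and only decorated, whereas step 4 creates it. Mechanistically its regiochemistry rests on aryne polarisation, where in step 4 the pattern is fixed by the connectivity of the chain. Step economy is about equal.

Key step: step 4

Remark (numbering): ring positions use chroman numbering (O1, C2–C4, C4a, C5–C8, C8a); positions of the open-chain precursor are called chain C1–C10 (ester carbon = chain C1), so the acyl-bearing ring carbon C8 (= chain C6) is not confused with the stereogenic chain C8.
Remark (stereochemistry): the bridging methine bears two identical (R)-configured aryl groups and is taken as non-stereogenic; 21 has two stereocentres, both R, and both come from 1.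
Remark (precursor): 9 is kept as the methyl ester so that base and leaving group are the same alkoxide; its C7 ketone is released only at the quench of step 3, and 9 is cyclised at once without long contact with silica or acid, which promote other cyclisation modes.
Remark (building block): 3-methylbut-2-enal (14) is chosen as the five-carbon unit of the pyran ring so that ring formation needs no Lewis acid; 2-methylbut-3-en-2-ol under BF3·OEt2 is kept as the fallback to step 6.

## Route

Step 1
Reactants: 1 (R)-2-methylbutanoic acid
Product: 3 (R)-N-methoxy-N,2-dimethylbutanamide, via acyl imidazole 2 (not isolated)
Conditions: 1,1'-carbonyldiimidazole (1.1 equiv), CH2Cl2, 0 °C to rt; then MeNHOMe·HCl (1.2 equiv), rt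
Reagents that add atoms: N,O-dimethylhydroxylamine hydrochloride, CNOC.Cl; 1,1'-carbonyldiimidazole, O=C(n1ccnc1)n1ccnc1 (imidazolyl group of 2 only)
Why: Activation as the acyl imidazole 2 and aminolysis is a standard amide formation that avoids an acid chloride and any ketene pathway, so the α-stereocentre of 1 should be carried over unchanged.

Step 2
Reactants: 4 methyl acetoacetate; 5 N-methoxy-N-methylacetamide
Product: 7 methyl 3,5-dioxohexanoate, via dilithium dianion 6 (not isolated)
Conditions: LiN(iPr)2 (2.2 equiv), THF, −78 to 0 °C; then 5 (0.9 equiv), −78 to 0 °C; cold aq HCl
Reagents that add atoms: lithium diisopropylamide, [Li+].CC(C)[N-]C(C)C (lithium of 6 only)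
Why: γ-Acylation of a β-keto ester dianion, a known reaction: the terminal carbanion of 6 is its most nucleophilic site. The N-methoxy-N-methylamide releases the new ketone only at the acidic quench, so the more acidic product cannot protonate unreacted 6.

Step 3
Reactants: 7 methyl 3,5-dioxohexanoate; 3 (R)-N-methoxy-N,2-dimethylbutanamide
Product: 9 methyl (R)-8-methyl-3,5,7-trioxodecanoate, via trilithium trianion 8 (not isolated)
Conditions: LiN(iPr)2 (3.3 equiv), THF, 0 °C; then 3 (0.85 equiv), −78 to 0 °C; pour into cold dilute HCl; crude 9 used at once
Reagents that add atoms: lithium diisopropylamide, [Li+].CC(C)[N-]C(C)C (lithium of 8 only)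
Why: Terminal C-acylation of a 3,5-diketo ester trianion (polyketide-type chain extension, known): the last-formed, least stabilised carbanion of 8 reacts first, and the ketone at chain C7 appears only at the quench, where it is at once part of a β-diketone enolised towards C6 and away from the stereocentre. Addition to the amide carbonyl should outrun removal of the hindered tertiary α-proton of 3, the one threat to configuration in this step.

Step 4
Reactants: 9 methyl (R)-8-methyl-3,5,7-trioxodecanoate
Product: 12 (R)-2-methyl-1-(2,4,6-trihydroxyphenyl)butan-1-one, via magnesium bis-enolate 10 (not isolated), via cyclic triketone 11 (not isolated)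
Conditions: Mg(OMe)2 (3 equiv), MeOH, rt to 50 °C, under N2; then cold 1 M HCl
Reagents that add atoms: magnesium methoxide, [Mg+2].C[O-].C[O-] (magnesium of 10 only)
Why: Mg(OMe)2 should deprotonate the two most acidic methylenes of 9, chain C4 and chain C6 (each between two ketones), and hold the bis-enolate 10 as a folded magnesium chelate, while chain C2 stays largely un-ionised so that the ester carbon C1 remains electrophilic and is activated by the metal. Chain C6 then attacks C1 in an intramolecular Claisen (Dieckmann-type) acyl substitution, methoxide leaves, and the triketone 11 enolises three times to the phenoxide of 12, an aromatisation that makes the closure irreversible. The closest known reaction type is the biomimetic Mg(OMe)2-mediated cyclisation of 3,5,7-triketo esters, and of the pyrones derived from them, to acylphloroglucinols. Ring A closes in the 6-exo-trig mode by attack of the central carbon of a 1,3-diketonate on an exocyclic C=O, which is favoured whether the enolate is counted as endo or exo to the new ring. No stereocentre is formed; the existing one at chain C8 lies next to a ketone that is enolised towards C6, on a chain already carrying two negative charges, so a further deprotonation at this tertiary carbon by a weak alkoxide base is unlikely. The selectivity needed is Claisen folding over aldol folding (chain C2 onto the C7 ketone, which would lead to a resorcylate) and over closure through oxygen to a pyrone or pyranone. It is secured by the mild chelating base that leaves C2 un-ionised, by the α-branch that shields the C7 carbonyl, and by methoxide being both base and leaving group, so that a pyrone formed by lactonisation is reopened to the same chain and no ester exchange can occur. Quenching into cold dilute acid limits acid-catalysed pyranone formation from any unreacted 9.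

Step 5
Reactants: 12 (R)-2-methyl-1-(2,4,6-trihydroxyphenyl)butan-1-one
Product: 13 (R)-1-[4-(benzyloxy)-2,6-dihydroxyphenyl]-2-methylbutan-1-one
Conditions: BnBr (1.0 equiv), K2CO3 (1.0 equiv), DMF, 0 °C to rt, under N2
Reagents that add atoms: benzyl bromide, BrCc1ccccc1
Why: Williamson etherification with one equivalent each of base and halide: the para hydroxyl is the most acidic (its phenoxide is a vinylogous carboxylate of the ketone) and is neither hydrogen-bonded to the carbonyl nor flanked by the acyl group, so the mono-anion should alkylate there first. The weak base does not enolise the ketone.

Step 6
Reactants: 13 (R)-1-[4-(benzyloxy)-2,6-dihydroxyphenyl]-2-methylbutan-1-one; 14 3-methylbut-2-enal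
Product: 16 (R)-1-[5-(benzyloxy)-7-hydroxy-2,2-dimethyl-2H-chromen-8-yl]-2-methylbutan-1-one, via dienone 15 (not isolated)
Conditions: 14 (1.3 equiv), ethylenediammonium diacetate (10 mol %), toluene, 80 °C
Reagents that add atoms: none
Why: Ammonium-salt-catalysed Knoevenagel-type condensation of the enal at a ring carbon ortho to a free phenol gives the dienone 15, which closes by oxa-6π electrocyclisation (formal chromene annulation, known for phloroglucinol-type phenols). With the para oxygen benzylated, both free ring carbons and both phenols of 13 are equivalent and only the 8-acyl chromene can form. The small excess of 14 and the chelated, deactivated remaining phenol should hold back a second annulation.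

Step 7
Reactants: 16 (R)-1-[5-(benzyloxy)-7-hydroxy-2,2-dimethyl-2H-chromen-8-yl]-2-methylbutan-1-one
Product: 18 (R)-1-(5,7-dihydroxy-2,2-dimethylchroman-8-yl)-2-methylbutan-1-one, via benzyl chroman 17 (not isolated)
Conditions: H2 (1 atm), 10% Pd/C, EtOAc, rt
Reagents that add atoms: none
Why: Heterogeneous hydrogenation should saturate the styrene-like C3–C4 double bond to give 17 and then cleave the benzyl ether by hydrogenolysis. The ketone, a chelated vinylogous ester, and the α-stereocentre should be untouched under neutral conditions at atmospheric pressure.

Step 8
Reactants: 18 (R)-1-(5,7-dihydroxy-2,2-dimethylchroman-8-yl)-2-methylbutan-1-one (two molecules); 19 6-methylheptanal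
Product: 21 1,1-bis{5,7-dihydroxy-2,2-dimethyl-8-[(R)-2-methylbutanoyl]chroman-6-yl}-6-methylheptane (target CNP0324275.1), via ortho-quinone methide 20 (not isolated)
Conditions: 18 (2.1 equiv), 19 (1.0 equiv), TsOH·H2O (10 mol %), MeCN/CH2Cl2, rt
Reagents that add atoms: none
Why: Acid-catalysed hydroxyalkylation at C6, the only free ring carbon (ortho to two phenols, para to O1), loss of water to the ortho-quinone methide 20 and Friedel–Crafts-type conjugate addition of a second molecule of 18; this is the known phenol–aldehyde condensation to 1,1-diarylalkanes. No stereocentre is created because the methine receives two identical (R)-configured aryl groups. Catalytic acid at room temperature and an excess of 18 are chosen to avoid ketone enolisation, xanthene formation and chain-side tautomerisation of 20.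

## Compound list

1 | (R)-2-methylbutanoic acid | CC[C@@H](C)C(=O)O | starting material
2 | (R)-1-(1H-imidazol-1-yl)-2-methylbutan-1-one (acyl imidazole, formed in the flask) | CC[C@@H](C)C(=O)n1ccnc1 | intermediate
3 | (R)-N-methoxy-N,2-dimethylbutanamide | CC[C@@H](C)C(=O)N(C)OC | intermediate
4 | methyl acetoacetate | COC(=O)CC(C)=O | starting material
5 | N-methoxy-N-methylacetamide | CC(=O)N(C)OC | starting material
6 | dilithium dianion of methyl acetoacetate (formed in the flask) | [Li+].[Li+].COC([O-])=CC(=C)[O-] | intermediate
7 | methyl 3,5-dioxohexanoate | COC(=O)CC(=O)CC(C)=O | intermediate
8 | trilithium trianion of methyl 3,5-dioxohexanoate (formed in the flask) | [Li+].[Li+].[Li+].COC([O-])=CC([O-])=CC(=C)[O-] | intermediate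
9 | methyl (R)-8-methyl-3,5,7-trioxodecanoate | COC(=O)CC(=O)CC(=O)CC(=O)[C@H](C)CC | intermediate
10 | magnesium bis-enolate of 9 at chain C4 and C6 (formed in the flask) | [Mg+2].COC(=O)CC([O-])=CC(=O)C=C([O-])[C@H](C)CC | intermediate
11 | 2-[(R)-2-methylbutanoyl]cyclohexane-1,3,5-trione (formed in the flask) | CC[C@@H](C)C(=O)C1C(=O)CC(=O)CC1=O | intermediate
12 | (R)-2-methyl-1-(2,4,6-trihydroxyphenyl)butan-1-one | CC[C@@H](C)C(=O)c1c(O)cc(O)cc1O | intermediate
13 | (R)-1-[4-(benzyloxy)-2,6-dihydroxyphenyl]-2-methylbutan-1-one | CC[C@@H](C)C(=O)c1c(O)cc(OCc2ccccc2)cc1O | intermediate
14 | 3-methylbut-2-enal | CC(C)=CC=O | starting material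
15 | 5-(benzyloxy)-3-hydroxy-2-[(R)-2-methylbutanoyl]-6-(3-methylbut-2-en-1-ylidene)cyclohexa-2,4-dien-1-one (formed in the flask) | CC[C@@H](C)C(=O)C1=C(O)C=C(OCc2ccccc2)C(=CC=C(C)C)C1=O | intermediate
16 | (R)-1-[5-(benzyloxy)-7-hydroxy-2,2-dimethyl-2H-chromen-8-yl]-2-methylbutan-1-one | CC[C@@H](C)C(=O)c1c(O)cc(OCc2ccccc2)c2c1OC(C)(C)C=C2 | intermediate
17 | (R)-1-[5-(benzyloxy)-7-hydroxy-2,2-dimethylchroman-8-yl]-2-methylbutan-1-one (formed in the flask) | CC[C@@H](C)C(=O)c1c(O)cc(OCc2ccccc2)c2c1OC(C)(C)CC2 | intermediate
18 | (R)-1-(5,7-dihydroxy-2,2-dimethylchroman-8-yl)-2-methylbutan-1-one | CC[C@@H](C)C(=O)c1c(O)cc(O)c2c1OC(C)(C)CC2 | intermediate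
19 | 6-methylheptanal | CC(C)CCCCC=O | starting material
20 | 7-hydroxy-2,2-dimethyl-8-[(R)-2-methylbutanoyl]-6-(6-methylheptylidene)-3,4-dihydro-2H-chromen-5(6H)-one (formed in the flask) | CC[C@@H](C)C(=O)C1=C(O)C(=CCCCCC(C)C)C(=O)C2=C1OC(C)(C)CC2 | intermediate
21 | 1,1-bis{5,7-dihydroxy-2,2-dimethyl-8-[(R)-2-methylbutanoyl]chroman-6-yl}-6-methylheptane (CNP0324275.1) | CC[C@@H](C)C(=O)c1c(O)c(C(CCCCC(C)C)c2c(O)c3c(c(C(=O)[C@H](C)CC)c2O)OC(C)(C)CC3)c(O)c2c1OC(C)(C)CC2 | target

## Step count and least certain steps

Total: 8 steps. Longest linear sequence: 7 steps (steps 2 to 8 from 4, or steps 1 and 3 to 8 from 1).

Step 4 (key step). Most likely failure: folding in the aldol sense or closure through oxygen, if chain C2 becomes ionised or acid builds up at work-up; slow loss of configuration at chain C8 on long heating in methoxide is the second concern. Fallback: the ring is bought and not built. Setting out from 1, oxalyl chloride with catalytic DMF would give (R)-2-methylbutanoyl chloride F1, which would acylate phloroglucinol under AlCl3 in CH2Cl2/nitrobenzene at 0 °C to rt (Friedel–Crafts C-acylation, all three ring carbons being equivalent); the route is rejoined at 12. The configuration of 12 made this way would need checking, because the acylium/ketene manifold can erode it.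

Step 8. Most likely failure: stalling after the first hydroxyalkylation, because the second arylation creates a very crowded diarylmethine, with 20 diverted by chain-side tautomerisation or by condensation to a xanthene when the acid is pushed; stronger acid also invites enolisation of the ketones. Fallback: the two C–C bonds are formed in separate, acid-free operations. Setting out from 18, condensation with 19 and morpholine in EtOH at rt (phenolic Mannich reaction) would give the Mannich base (2R)-1-{5,7-dihydroxy-2,2-dimethyl-6-[6-methyl-1-(morpholin-4-yl)heptyl]chroman-8-yl}-2-methylbutan-1-one F2 (a diastereomer mixture at the aminoalkyl carbon, which is of no consequence). Heating F2 with one further equivalent of 18 in toluene at 90 °C would expel morpholine, regenerate 20 under neutral conditions and let it be trapped; the route is rejoined at 21.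

Step 3. Most likely failure: proton transfer from 3 to the strongly basic terminus of 8, which would lower conversion and erode configuration, together with self-condensation of 8 at 0 °C. Fallback: a less basic nucleophile and a masked ester. Setting out from 3, commercial 2,2,6-trimethyl-4H-1,3-dioxin-4-one would be deprotonated with LiN(SiMe3)2 and C-acetylated with acetyl chloride to 2,2-dimethyl-6-(2-oxopropyl)-4H-1,3-dioxin-4-one F3. The dianion of F3 (LiN(iPr)2, 2 equiv, THF, −78 °C) would be acylated at its terminal carbon by 3 to give 2,2-dimethyl-6-[(R)-5-methyl-2,4-dioxoheptyl]-4H-1,3-dioxin-4-one F4. Heating F4 in toluene containing MeOH at about 100 °C would release acetone and the acylketene (R)-8-methyl-3,5,7-trioxodec-1-en-1-one F5, which MeOH traps as 9, where the route is rejoined.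

Step 5. Most likely failure: over-alkylation to a dibenzyl ether and some C-benzylation of the ambident phloroglucinol anion, because the acidity gap between para and ortho hydroxyls is modest. Fallback: the over-alkylation is made the aim. Setting out from 12, BnBr (2.2 equiv) and K2CO3 in refluxing acetone would give (R)-1-[2,4-bis(benzyloxy)-6-hydroxyphenyl]-2-methylbutan-1-one F6 (identical with A7), in which only the chelated hydroxyl is free. Chromene annulation with 14 at the ring carbon next to that hydroxyl (PhB(OH)2, AcOH, toluene, reflux) would give (R)-1-[5,7-bis(benzyloxy)-2,2-dimethyl-2H-chromen-8-yl]-2-methylbutan-1-one F7. Hydrogenation over Pd/C as in step 7 would remove both benzyl groups and saturate the ring, rejoining the route at 18.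

Step 6. Most likely failure: a second annulation at the remaining free ring carbon and phenol, or slow condensation because the acyl group deactivates the ring, so that heating has to be prolonged. Fallback: the pyran ring is made directly at the chroman level by Friedel–Crafts chemistry. Setting out from 13, 2-methylbut-3-en-2-ol and BF3·OEt2 in dioxane at rt would C-prenylate one of the two equivalent ring carbons to give (R)-1-[4-(benzyloxy)-2,6-dihydroxy-3-(3-methylbut-2-en-1-yl)phenyl]-2-methylbutan-1-one F8. Under the same acid (or on brief warming with TsOH) F8 would add its neighbouring phenol across the alkene to give 17, which would be isolated and hydrogenolysed as in the second half of step 7; the route is rejoined at 17. The cost is exposure of the benzyl ether and the α-stereocentre to Lewis acid, which is why this is not the first choice.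

Further compounds

F1 | step 4 | (R)-2-methylbutanoyl chloride | CC[C@@H](C)C(Cl)=O
F2 | step 8 | (2R)-1-{5,7-dihydroxy-2,2-dimethyl-6-[6-methyl-1-(morpholin-4-yl)heptyl]chroman-8-yl}-2-methylbutan-1-one | CC[C@@H](C)C(=O)c1c(O)c(C(CCCCC(C)C)N2CCOCC2)c(O)c2c1OC(C)(C)CC2
F3 | step 3 | 2,2-dimethyl-6-(2-oxopropyl)-4H-1,3-dioxin-4-one | CC(=O)CC1=CC(=O)OC(C)(C)O1
F4 | step 3 | 2,2-dimethyl-6-[(R)-5-methyl-2,4-dioxoheptyl]-4H-1,3-dioxin-4-one | CC[C@@H](C)C(=O)CC(=O)CC1=CC(=O)OC(C)(C)O1
F5 | step 3 | (R)-8-methyl-3,5,7-trioxodec-1-en-1-one (acylketene) | CC[C@@H](C)C(=O)CC(=O)CC(=O)C=C=O
F6 | step 5 | (R)-1-[2,4-bis(benzyloxy)-6-hydroxyphenyl]-2-methylbutan-1-one | CC[C@@H](C)C(=O)c1c(O)cc(OCc2ccccc2)cc1OCc1ccccc1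
F7 | step 5 | (R)-1-[5,7-bis(benzyloxy)-2,2-dimethyl-2H-chromen-8-yl]-2-methylbutan-1-one | CC[C@@H](C)C(=O)c1c(OCc2ccccc2)cc(OCc2ccccc2)c2c1OC(C)(C)C=C2
F8 | step 6 | (R)-1-[4-(benzyloxy)-2,6-dihydroxy-3-(3-methylbut-2-en-1-yl)phenyl]-2-methylbutan-1-one | CC[C@@H](C)C(=O)c1c(O)cc(OCc2ccccc2)c(CC=C(C)C)c1O
A1 | alternative 1 | 6,6'-(6-methylheptane-1,1-diyl)bis[5,7-bis(benzyloxy)-2,2-dimethylchroman-8-carbaldehyde] | O=Cc1c(OCc2ccccc2)c(C(CCCCC(C)C)c2c(OCc3ccccc3)c3c(c(C=O)c2OCc2ccccc2)OC(C)(C)CC3)c(OCc2ccccc2)c2c1OC(C)(C)CC2
A2 | alternative 1 | bis[(1R,2R)-1-hydroxy-2-methylbut-3-enyl] tetra-O-benzyl bridged dimer (anti homoallylic alcohol at each C8) | C=C[C@@H](C)[C@@H](O)c1c(OCc2ccccc2)c(C(CCCCC(C)C)c2c(OCc3ccccc3)c3c(c([C@H](O)[C@H](C)C=C)c2OCc2ccccc2)OC(C)(C)CC3)c(OCc2ccccc2)c2c1OC(C)(C)CC2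
A3 | alternative 2 | 6-methylheptane-1,1-diyl-bridged bis[(R)-2-methylbutanoylphloroglucinol], para-O-benzyl and distal ortho-O-(2-methylbut-3-yn-2-yl) on each ring | CC[C@@H](C)C(=O)c1c(O)c(C(CCCCC(C)C)c2c(OCc3ccccc3)cc(OC(C)(C)C#C)c(C(=O)[C@H](C)CC)c2O)c(OCc2ccccc2)cc1OC(C)(C)C#C
A4 | alternative 2 | bridged bis(2,2-dimethyl-2H-chromene), 5,5'-di-O-benzyl | CC[C@@H](C)C(=O)c1c(O)c(C(CCCCC(C)C)c2c(OCc3ccccc3)c3c(c(C(=O)[C@H](C)CC)c2O)OC(C)(C)C=C3)c(OCc2ccccc2)c2c1OC(C)(C)C=C2
A5 | alternative 3 | 3,5-bis(benzyloxy)-2-(trimethylsilyl)phenyl trifluoromethanesulfonate | C[Si](C)(C)c1c(OS(=O)(=O)C(F)(F)F)cc(OCc2ccccc2)cc1OCc1ccccc1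
A6 | alternative 3 | 3,5-bis(benzyloxy)benzyne | C1(OCc2ccccc2)=CC(OCc2ccccc2)=CC#C1
A7 | alternative 3 | (R)-1-[2,4-bis(benzyloxy)-6-hydroxyphenyl]-2-methylbutan-1-one | CC[C@@H](C)C(=O)c1c(O)cc(OCc2ccccc2)cc1OCc1ccccc1
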